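**Retrosynthetic overview**
- Last step is a global desilylation; before it, one C(sp3)–C(sp2) Negishi coupling joins a lactone-CH2ZnI fragment to a 5-bromo-2,3-dihydrobenzofuran fragment of similar size.
- The dihydrobenzofuran closes by an intramolecular 1,6-oxa-Michael addition of a phenoxide onto a p-quinone methide that fluoride releases from a bis-silyl diacetate. Its C3 centre comes from an Evans aldol; C2 is set trans in the ring closure.
- The lactone ring comes from an Evans titanium-enolate benzyloxymethylation of a succinate imide, then reduction and lactonisation. The α-benzyl group is added by trans-selective enolate alkylation.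
- Ring order: lactone and dihydrobenzofuran are each formed inside their own branch; no ring is formed after the union.

Assumption: the target is taken exactly as drawn, (3R,4R) in the lactone and (2S,3R) in the dihydrobenzofuran, and all seven starting materials are taken as commercial. TBS = tert-butyldimethylsilyl.

**Branch A: dihydrobenzofuran bromide**

Step 1
Reactants: 1 vanillin
Product: 2 4-(TBS-oxy)-3-methoxybenzaldehyde
Conditions: TBSCl, imidazole, DMF, rt
Reagents that add atoms: tert-butyldimethylsilyl chloride, CC(C)(C)[Si](C)(C)Cl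
Why: Phenol silylation; the aryl TBS ether survives the later enolate, hydride and Pd steps and later serves as the fluoride trigger.

Step 2
Reactants: 3 4-bromo-2-methoxyphenol; 4 allyl bromide
Product: 5 1-(allyloxy)-4-bromo-2-methoxybenzene
Conditions: K2CO3, acetone, reflux
Reagents that add atoms: none
Why: Williamson ether synthesis of a phenoxide with a reactive allylic bromide.

Step 3
Reactants: 5 1-(allyloxy)-4-bromo-2-methoxybenzene
Product: 7 2-allyl-4-bromo-6-methoxyphenol, via ortho-dienone 6 (not isolated)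
Conditions: N,N-diethylaniline, 200 °C
Reagents that add atoms: none
Why: Aromatic Claisen rearrangement; only one ortho position is free, so the [3,3] shift and tautomerisation give one regioisomer.

Step 4
Reactants: 7 2-allyl-4-bromo-6-methoxyphenol
Product: 8 (2-allyl-4-bromo-6-methoxyphenoxy)(tert-butyl)dimethylsilane
Conditions: TBSCl, imidazole, DMF, 40 °C
Reagents that add atoms: tert-butyldimethylsilyl chloride, CC(C)(C)[Si](C)(C)Cl
Why: Silylation masks the phenol, which would otherwise be oxidised by periodate and would lactonise onto the later acid.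

Step 5
Reactants: 8 (2-allyl-4-bromo-6-methoxyphenoxy)(tert-butyl)dimethylsilane
Product: 10 2-[5-bromo-2-(TBS-oxy)-3-methoxyphenyl]acetaldehyde, via diol 9 (not isolated)
Conditions: OsO4 (2 mol %), NaIO4 (4 equiv), 2,6-lutidine, dioxane/H2O 3:1, rt
Reagents that add atoms: osmium tetroxide, O=[Os](=O)(=O)=O (catalytic oxygen carrier); sodium periodate, [Na+].[O-]I(=O)(=O)=O (terminal oxygen source)
Why: Lemieux–Johnson oxidation cleaves the terminal alkene by dihydroxylation and glycol cleavage without touching the electron-rich ring.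

Step 6
Reactants: 10 2-[5-bromo-2-(TBS-oxy)-3-methoxyphenyl]acetaldehyde
Product: 11 2-[5-bromo-2-(TBS-oxy)-3-methoxyphenyl]acetic acid
Conditions: NaClO2, NaH2PO4, 2-methylbut-2-ene, t-BuOH/H2O, 0 °C to rt
Reagents that add atoms: sodium chlorite, [Na+].[O-]Cl=O
Why: Pinnick oxidation takes the crude aldehyde to the acid under buffered conditions that leave the aryl silyl ether intact.

Step 7
Reactants: 11 2-[5-bromo-2-(TBS-oxy)-3-methoxyphenyl]acetic acid; 12 (S)-4-benzyloxazolidin-2-one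
Product: 14 (S)-4-benzyl-3-{2-[5-bromo-2-(TBS-oxy)-3-methoxyphenyl]acetyl}oxazolidin-2-one, via mixed pivalic anhydride 13 (not isolated)
Conditions: PivCl, Et3N, THF, −20 °C; then 12, LiCl, −20 °C to rt
Reagents that add atoms: none
Why: N-acylation of the auxiliary through the mixed anhydride, which reacts at the unhindered aryl-acetyl carbonyl.

Step 8
Reactants: 14 (S)-4-benzyl-3-{2-[5-bromo-2-(TBS-oxy)-3-methoxyphenyl]acetyl}oxazolidin-2-one; 2 4-(TBS-oxy)-3-methoxybenzaldehyde
Product: 16 (S)-4-benzyl-3-{(2S,3S)-2-[5-bromo-2-(TBS-oxy)-3-methoxyphenyl]-3-hydroxy-3-[4-(TBS-oxy)-3-methoxyphenyl]propanoyl}oxazolidin-2-one, via Z-boron enolate 15 (not isolated)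
Conditions: Bu2BOTf, i-Pr2NEt, CH2Cl2, −78 to 0 °C; then 2, −78 to 0 °C; pH 7 buffer, MeOH, 30% H2O2, 0 °C
Reagents that add atoms: none
Why: Evans syn-aldol through a Zimmerman–Traxler transition state; the (S)-auxiliary fixes the α-centre as 2S (the future C3), and the carbinol centre (3S) is erased later, so only the enolate face selectivity matters.

Step 9
Reactants: 16 the aldol adduct
Product: 17 (1S,2R)-2-[5-bromo-2-(TBS-oxy)-3-methoxyphenyl]-1-[4-(TBS-oxy)-3-methoxyphenyl]propane-1,3-diol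
Conditions: LiBH4, MeOH (1 equiv), THF, 0 °C
Reagents that add atoms: none
Why: Reductive cleavage of the imide gives the primary alcohol and makes the former α-carbon non-acidic, so it cannot epimerise or undergo retro-aldol later.

Step 10
Reactants: 17 the 1,3-diol
Product: 18 (1S,2R)-2-[5-bromo-2-(TBS-oxy)-3-methoxyphenyl]-1-[4-(TBS-oxy)-3-methoxyphenyl]propane-1,3-diyl diacetate
Conditions: Ac2O, pyridine, DMAP (cat.), CH2Cl2, rt
Reagents that add atoms: acetic anhydride, CC(=O)OC(C)=O
Why: Exhaustive acetylation avoids any selectivity issue and turns the benzylic oxygen into a leaving group para to the masked phenol.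

Step 11
Reactants: 18 the diacetate
Product: 20 [(2S,3R)-5-bromo-2-(4-hydroxy-3-methoxyphenyl)-7-methoxy-2,3-dihydrobenzofuran-3-yl]methyl acetate, via p-quinone methide 19 (not isolated)
Conditions: TBAF (3 equiv), THF, 0 °C to rt
Reagents that add atoms: none
Why: Fluoride unmasks both phenoxides, the para one expels benzylic acetate (1,6-elimination) and the ortho one closes the ring by 5-exo intramolecular oxa-Michael (1,6-conjugate) addition; C2 forms trans to the C3 substituent (2S), the kinetically and thermodynamically favoured arrangement of this reversible addition.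

Step 12
Reactants: 20 the dihydrobenzofuran acetate
Product: 21 4-[(2S,3R)-5-bromo-3-(hydroxymethyl)-7-methoxy-2,3-dihydrobenzofuran-2-yl]-2-methoxyphenol
Conditions: K2CO3, MeOH, rt
Reagents that add atoms: none
Why: Base-catalysed transesterification removes the primary acetate while no lactone is yet present.

Step 13
Reactants: 21 the phenol alcohol
Product: 22 (2S,3R)-5-bromo-2-[4-(TBS-oxy)-3-methoxyphenyl]-3-[(TBS-oxy)methyl]-7-methoxy-2,3-dihydrobenzofuran
Conditions: TBSCl (2.5 equiv), imidazole, DMF, rt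
Reagents that add atoms: tert-butyldimethylsilyl chloride, CC(C)(C)[Si](C)(C)Cl
Why: Double silylation removes both acidic protons before the organozinc coupling and lets one fluoride step deprotect everything at the end.

**Branch B: iodomethyl lactone**

Step 14
Reactants: 2 4-(TBS-oxy)-3-methoxybenzaldehyde
Product: 23 [4-(TBS-oxy)-3-methoxyphenyl]methanol
Conditions: NaBH4, THF/MeOH 10:1, 0 °C
Reagents that add atoms: none
Why: Chemoselective borohydride reduction of the aldehyde.

Step 15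
Reactants: 23 [4-(TBS-oxy)-3-methoxyphenyl]methanol
Product: 24 [4-(bromomethyl)-2-methoxyphenoxy](tert-butyl)dimethylsilane
Conditions: CBr4, PPh3, CH2Cl2, 0 °C (used directly)
Reagents that add atoms: carbon tetrabromide, BrC(Br)(Br)Br
Why: Appel bromination under neutral conditions, which this acid-sensitive electron-rich benzylic bromide requires.

Step 16
Reactants: 25 4-(tert-butoxy)-4-oxobutanoic acid; 26 (R)-4-benzyloxazolidin-2-one
Product: 28 tert-butyl 4-[(R)-4-benzyl-2-oxooxazolidin-3-yl]-4-oxobutanoate, via mixed pivalic anhydride 27 (not isolated)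
Conditions: PivCl, Et3N, THF, −20 °C; then 26, LiCl, rt
Reagents that add atoms: none
Why: N-acylation through the mixed anhydride; the tert-butyl ester is inert.

Step 17
Reactants: 28 the succinate imide; 29 benzyl chloromethyl ether
Product: 31 tert-butyl (S)-3-[(benzyloxy)methyl]-4-[(R)-4-benzyl-2-oxooxazolidin-3-yl]-4-oxobutanoate, via titanium enolate 30 (not isolated)
Conditions: TiCl4, i-Pr2NEt, CH2Cl2, 0 °C; then 29, 0 °C
Reagents that add atoms: none
Why: Evans titanium-enolate alkylation; the chelated Z-enolate is attacked on the face opposite the auxiliary benzyl group, which sets the new centre as S (the future lactone C4).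

Step 18
Reactants: 31 the alkylated imide
Product: 33 (S)-4-[(benzyloxy)methyl]dihydrofuran-2(3H)-one, via hydroxy ester 32 (not isolated)
Conditions: LiBH4, MeOH (1 equiv), THF, 0 °C; then TFA, CH2Cl2, rt
Reagents that add atoms: none
Why: The imide carbonyl is reduced in preference to the tert-butyl ester, and acid then cleaves that ester and closes the γ-lactone without touching the stereocentre.

Step 19
Reactants: 33 the lactone; 24 the benzylic bromide
Product: 35 (3R,4S)-4-[(benzyloxy)methyl]-3-[4-(TBS-oxy)-3-methoxybenzyl]dihydrofuran-2(3H)-one, via lithium enolate 34 (not isolated)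
Conditions: LiHMDS, THF, −78 °C; then 24, DMPU, −78 to −40 °C
Reagents that add atoms: none
Why: Lactone enolate alkylation; the bromide approaches anti to the C4 substituent, giving the trans (3R) product.

Step 20
Reactants: 35 the benzyl ether
Product: 36 (3R,4S)-4-(hydroxymethyl)-3-[4-(TBS-oxy)-3-methoxybenzyl]dihydrofuran-2(3H)-one
Conditions: H2 (1 atm), 10% Pd/C, EtOAc, rt
Reagents that add atoms: none
Why: Neutral hydrogenolysis of the benzyl ether; neutral conditions also prevent translactonisation of the free hydroxymethyl lactone.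

Step 21
Reactants: 36 the alcohol
Product: 37 (3R,4R)-4-(iodomethyl)-3-[4-(TBS-oxy)-3-methoxybenzyl]dihydrofuran-2(3H)-one
Conditions: I2, PPh3, imidazole, CH2Cl2, 0 °C to rt
Reagents that add atoms: iodine, II
Why: Appel-type (Garegg–Samuelsson) iodination of a primary alcohol; no stereocentre is involved.

**Union and end game**

Step 22
Reactants: 37 the iodide; 22 the aryl bromide
Product: 39 tris-TBS lappaol A, via alkylzinc iodide 38 (not isolated)
Conditions: Zn dust (activated with TMSCl and 1,2-dibromoethane), DMF, rt; then 22, Pd2(dba)3 (2.5 mol %), SPhos (10 mol %), THF/DMF, 50 °C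
Reagents that add atoms: none
Why: Negishi coupling of a primary alkylzinc (inert to the lactone and silyl ethers) with an unhindered aryl bromide; the bulky biaryl phosphine favours reductive elimination over β-hydride elimination, and no stereocentre is touched.

Step 23
Reactants: 39 tris-TBS lappaol A
Product: 40 lappaol A
Conditions: TBAF, AcOH (1:1, 4 equiv), THF, 0 °C to rt
Reagents that add atoms: none
Why: Buffered fluoride desilylation removes the two aryl and one alkyl TBS groups without opening or epimerising the trans-lactone.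

**Compound list**

1 | vanillin | COc1cc(C=O)ccc1O | starting material
2 | 4-(TBS-oxy)-3-methoxybenzaldehyde | COc1cc(C=O)ccc1O[Si](C)(C)C(C)(C)C | intermediate
3 | 4-bromo-2-methoxyphenol | COc1cc(Br)ccc1O | starting material
4 | allyl bromide | C=CCBr | starting material
5 | 1-(allyloxy)-4-bromo-2-methoxybenzene | COc1cc(Br)ccc1OCC=C | intermediate
6 | 6-allyl-4-bromo-2-methoxycyclohexa-2,4-dien-1-one (racemic, not isolated) | COC1=CC(Br)=CC(CC=C)C1=O | intermediate
7 | 2-allyl-4-bromo-6-methoxyphenol | COc1cc(Br)cc(CC=C)c1O | intermediate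
8 | (2-allyl-4-bromo-6-methoxyphenoxy)(tert-butyl)dimethylsilane | COc1cc(Br)cc(CC=C)c1O[Si](C)(C)C(C)(C)C | intermediate
9 | 3-[5-bromo-2-(TBS-oxy)-3-methoxyphenyl]propane-1,2-diol (racemic, not isolated) | COc1cc(Br)cc(CC(O)CO)c1O[Si](C)(C)C(C)(C)C | intermediate
10 | 2-[5-bromo-2-(TBS-oxy)-3-methoxyphenyl]acetaldehyde | COc1cc(Br)cc(CC=O)c1O[Si](C)(C)C(C)(C)C | intermediate
11 | 2-[5-bromo-2-(TBS-oxy)-3-methoxyphenyl]acetic acid | COc1cc(Br)cc(CC(=O)O)c1O[Si](C)(C)C(C)(C)C | intermediate
12 | (S)-4-benzyloxazolidin-2-one | O=C1N[C@@H](Cc2ccccc2)CO1 | starting material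
13 | mixed pivalic anhydride of 11 (not isolated) | COc1cc(Br)cc(CC(=O)OC(=O)C(C)(C)C)c1O[Si](C)(C)C(C)(C)C | intermediate
14 | (S)-4-benzyl-3-{2-[5-bromo-2-(TBS-oxy)-3-methoxyphenyl]acetyl}oxazolidin-2-one | COc1cc(Br)cc(CC(=O)N2[C@@H](Cc3ccccc3)COC2=O)c1O[Si](C)(C)C(C)(C)C | intermediate
15 | Z-dibutylboron enolate of 14 (not isolated) | CCCCB(CCCC)O/C(=C\c1cc(Br)cc(OC)c1O[Si](C)(C)C(C)(C)C)N1[C@@H](Cc2ccccc2)COC1=O | intermediate
16 | (S)-4-benzyl-3-{(2S,3S)-2-[5-bromo-2-(TBS-oxy)-3-methoxyphenyl]-3-hydroxy-3-[4-(TBS-oxy)-3-methoxyphenyl]propanoyl}oxazolidin-2-one | O=C1OC[C@H](Cc2ccccc2)N1C(=O)[C@@H](c1cc(Br)cc(OC)c1O[Si](C)(C)C(C)(C)C)[C@H](O)c1ccc(O[Si](C)(C)C(C)(C)C)c(OC)c1 | intermediate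
17 | (1S,2R)-2-[5-bromo-2-(TBS-oxy)-3-methoxyphenyl]-1-[4-(TBS-oxy)-3-methoxyphenyl]propane-1,3-diol | OC[C@@H](c1cc(Br)cc(OC)c1O[Si](C)(C)C(C)(C)C)[C@H](O)c1ccc(O[Si](C)(C)C(C)(C)C)c(OC)c1 | intermediate
18 | (1S,2R)-diacetate of 17 | CC(=O)OC[C@@H](c1cc(Br)cc(OC)c1O[Si](C)(C)C(C)(C)C)[C@H](OC(C)=O)c1ccc(O[Si](C)(C)C(C)(C)C)c(OC)c1 | intermediate
19 | (R)-3-(5-bromo-2-hydroxy-3-methoxyphenyl)-... p-quinone methide: 4-[(R)-3-acetoxy-2-(5-bromo-2-hydroxy-3-methoxyphenyl)propylidene]-2-methoxycyclohexa-2,5-dien-1-one (not isolated) | COC1=CC(=C[C@@H](COC(C)=O)c2cc(Br)cc(OC)c2O)C=CC1=O | intermediate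
20 | [(2S,3R)-5-bromo-2-(4-hydroxy-3-methoxyphenyl)-7-methoxy-2,3-dihydrobenzofuran-3-yl]methyl acetate | Brc1cc(OC)c2c(c1)[C@H](COC(C)=O)[C@@H](c1ccc(O)c(OC)c1)O2 | intermediate
21 | 4-[(2S,3R)-5-bromo-3-(hydroxymethyl)-7-methoxy-2,3-dihydrobenzofuran-2-yl]-2-methoxyphenol | Brc1cc(OC)c2c(c1)[C@H](CO)[C@@H](c1ccc(O)c(OC)c1)O2 | intermediate
22 | (2S,3R)-5-bromo-2-[4-(TBS-oxy)-3-methoxyphenyl]-3-[(TBS-oxy)methyl]-7-methoxy-2,3-dihydrobenzofuran | Brc1cc(OC)c2c(c1)[C@H](CO[Si](C)(C)C(C)(C)C)[C@@H](c1ccc(O[Si](C)(C)C(C)(C)C)c(OC)c1)O2 | intermediate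
23 | [4-(TBS-oxy)-3-methoxyphenyl]methanol | COc1cc(CO)ccc1O[Si](C)(C)C(C)(C)C | intermediate
24 | [4-(bromomethyl)-2-methoxyphenoxy](tert-butyl)dimethylsilane | COc1cc(CBr)ccc1O[Si](C)(C)C(C)(C)C | intermediate
25 | 4-(tert-butoxy)-4-oxobutanoic acid | CC(C)(C)OC(=O)CCC(=O)O | starting material
26 | (R)-4-benzyloxazolidin-2-one | O=C1N[C@H](Cc2ccccc2)CO1 | starting material
27 | mixed pivalic anhydride of 25 (not isolated) | CC(C)(C)OC(=O)CCC(=O)OC(=O)C(C)(C)C | intermediate
28 | tert-butyl 4-[(R)-4-benzyl-2-oxooxazolidin-3-yl]-4-oxobutanoate | CC(C)(C)OC(=O)CCC(=O)N1[C@H](Cc2ccccc2)COC1=O | intermediate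
29 | benzyl chloromethyl ether | ClCOCc1ccccc1 | starting material
30 | Z-trichlorotitanium enolate of 28 (not isolated) | Cl[Ti](Cl)(Cl)O/C(=C\CC(=O)OC(C)(C)C)N1[C@H](Cc2ccccc2)COC1=O | intermediate
31 | tert-butyl (S)-3-[(benzyloxy)methyl]-4-[(R)-4-benzyl-2-oxooxazolidin-3-yl]-4-oxobutanoate | O=C1OC[C@@H](Cc2ccccc2)N1C(=O)[C@@H](CC(=O)OC(C)(C)C)COCc1ccccc1 | intermediate
32 | tert-butyl (R)-4-(benzyloxy)-3-(hydroxymethyl)butanoate (not isolated) | OC[C@@H](CC(=O)OC(C)(C)C)COCc1ccccc1 | intermediate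
33 | (S)-4-[(benzyloxy)methyl]dihydrofuran-2(3H)-one | O=C1OC[C@H](COCc2ccccc2)C1 | intermediate
34 | lithium enolate of 33 (not isolated) | [Li]OC1=C[C@@H](COCc2ccccc2)CO1 | intermediate
35 | (3R,4S)-4-[(benzyloxy)methyl]-3-[4-(TBS-oxy)-3-methoxybenzyl]dihydrofuran-2(3H)-one | COc1cc(C[C@H]2C(=O)OC[C@@H]2COCc2ccccc2)ccc1O[Si](C)(C)C(C)(C)C | intermediate
36 | (3R,4S)-4-(hydroxymethyl)-3-[4-(TBS-oxy)-3-methoxybenzyl]dihydrofuran-2(3H)-one | COc1cc(C[C@H]2C(=O)OC[C@@H]2CO)ccc1O[Si](C)(C)C(C)(C)C | intermediate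
37 | (3R,4R)-4-(iodomethyl)-3-[4-(TBS-oxy)-3-methoxybenzyl]dihydrofuran-2(3H)-one | COc1cc(C[C@H]2C(=O)OC[C@@H]2CI)ccc1O[Si](C)(C)C(C)(C)C | intermediate
38 | {[(3R,4R)-5-oxo-4-[4-(TBS-oxy)-3-methoxybenzyl]tetrahydrofuran-3-yl]methyl}zinc iodide (not isolated) | COc1cc(C[C@H]2C(=O)OC[C@@H]2C[Zn]I)ccc1O[Si](C)(C)C(C)(C)C | intermediate
39 | tris-TBS lappaol A: (3R,4R)-lactone bearing 3-[4-(TBS-oxy)-3-methoxybenzyl] and 4-{[(2S,3R)-2-[4-(TBS-oxy)-3-methoxyphenyl]-3-[(TBS-oxy)methyl]-7-methoxy-2,3-dihydrobenzofuran-5-yl]methyl} | COc1cc(C[C@H]2C(=O)OC[C@@H]2Cc2cc(OC)c3c(c2)[C@H](CO[Si](C)(C)C(C)(C)C)[C@@H](c2ccc(O[Si](C)(C)C(C)(C)C)c(OC)c2)O3)ccc1O[Si](C)(C)C(C)(C)C | intermediate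
40 | lappaol A: (3R,4R)-3-(4-hydroxy-3-methoxybenzyl)-4-{[(2S,3R)-2-(4-hydroxy-3-methoxyphenyl)-3-(hydroxymethyl)-7-methoxy-2,3-dihydrobenzofuran-5-yl]methyl}dihydrofuran-2(3H)-one | COc1cc(C[C@H]2C(=O)OC[C@@H]2Cc2cc(OC)c3c(c2)[C@H](CO)[C@@H](c2ccc(O)c(OC)c2)O3)ccc1O | target

**Totals**
- Total step count: 23.
- Longest linear sequence: 14 steps (steps 2–13, then 22 and 23), which is 61% of the total.

**Three steps most likely to fail, with fallbacks**

Step 8 (boron aldol of an aryl-acetyl imide with an electron-rich aldehyde; risk of low conversion, retro-aldol or eroded face selectivity). The fallback sets the same centre by alkylation and makes the quinone methide by oxidation. It sets out from acid 11 and comes back at 20. Acid 11 is coupled under the step 7 conditions (through 13) with the enantiomeric auxiliary 26 to give (R)-4-benzyl-3-{2-[5-bromo-2-(TBS-oxy)-3-methoxyphenyl]acetyl}oxazolidin-2-one F1. Its sodium enolate (NaHMDS, THF, −78 °C) is benzylated with bromide 24 on the face opposite the auxiliary benzyl group to give (R)-4-benzyl-3-{(R)-2-[5-bromo-2-(TBS-oxy)-3-methoxyphenyl]-3-[4-(TBS-oxy)-3-methoxyphenyl]propanoyl}oxazolidin-2-one F2. LiBH4 gives (R)-2-[5-bromo-2-(TBS-oxy)-3-methoxyphenyl]-3-[4-(TBS-oxy)-3-methoxyphenyl]propan-1-ol F3, and Ac2O/pyridine gives (R)-2-[5-bromo-2-(TBS-oxy)-3-methoxyphenyl]-3-[4-(TBS-oxy)-3-methoxyphenyl]propyl acetate F4. TBAF then gives (R)-2-(5-bromo-2-hydroxy-3-methoxyphenyl)-3-(4-hydroxy-3-methoxyphenyl)propyl acetate F5. Ag2O (CH2Cl2, rt) oxidises the 4-alkylguaiacol ring of F5, the only phenol with a para CH2, to quinone methide 19, which closes to 20 as in step 11.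

Step 11 (fluoride-triggered quinone methide formation and oxa-Michael closure; risk that the quinone methide tautomerises to a stilbene or oligomerises before the hindered ortho silyl ether is cleaved). The fallback makes the quinone methide by acid-catalysed dehydration of the fully unmasked substrate. It sets out from diol 17 and comes back at 21, bypassing steps 10–12. TBAF (THF, 0 °C) gives (1S,2R)-2-(5-bromo-2-hydroxy-3-methoxyphenyl)-1-(4-hydroxy-3-methoxyphenyl)propane-1,3-diol F6, in which the ortho phenol is already free. Catalytic camphorsulfonic acid (CH2Cl2/MeCN, 0 °C) then removes water from the p-hydroxybenzylic carbinol to give 4-[(R)-2-(5-bromo-2-hydroxy-3-methoxyphenyl)-3-hydroxypropylidene]-2-methoxycyclohexa-2,5-dien-1-one F7. The neighbouring phenol traps F7 by the same 5-exo conjugate addition to give the trans product 21; the closure is reversible under acid, so the thermodynamic trans isomer accumulates.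

Step 22 (zinc insertion and Negishi coupling; risk of protodezincation or β-hydride elimination to the exo-methylene lactone). The fallback avoids any preformed organometallic. It sets out from 22 and 37 and comes back at 39. The two halides are joined directly by nickel-catalysed reductive cross-electrophile coupling (NiI2 10 mol %, 4,4′-di-tert-butyl-2,2′-bipyridine, Mn powder, NaI, DMA/pyridine, 60 °C). The alkyl iodide enters as a radical and the aryl bromide by oxidative addition to nickel, and the lactone and silyl ethers are tolerated.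

**Further compounds**

F1 | step 8 | (R)-4-benzyl-3-{2-[5-bromo-2-(TBS-oxy)-3-methoxyphenyl]acetyl}oxazolidin-2-one | COc1cc(Br)cc(CC(=O)N2[C@H](Cc3ccccc3)COC2=O)c1O[Si](C)(C)C(C)(C)C
F2 | step 8 | (R)-4-benzyl-3-{(R)-2-[5-bromo-2-(TBS-oxy)-3-methoxyphenyl]-3-[4-(TBS-oxy)-3-methoxyphenyl]propanoyl}oxazolidin-2-one | O=C1OC[C@@H](Cc2ccccc2)N1C(=O)[C@@H](c1cc(Br)cc(OC)c1O[Si](C)(C)C(C)(C)C)Cc1ccc(O[Si](C)(C)C(C)(C)C)c(OC)c1
F3 | step 8 | (R)-2-[5-bromo-2-(TBS-oxy)-3-methoxyphenyl]-3-[4-(TBS-oxy)-3-methoxyphenyl]propan-1-ol | OC[C@@H](c1cc(Br)cc(OC)c1O[Si](C)(C)C(C)(C)C)Cc1ccc(O[Si](C)(C)C(C)(C)C)c(OC)c1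
F4 | step 8 | (R)-2-[5-bromo-2-(TBS-oxy)-3-methoxyphenyl]-3-[4-(TBS-oxy)-3-methoxyphenyl]propyl acetate | CC(=O)OC[C@@H](c1cc(Br)cc(OC)c1O[Si](C)(C)C(C)(C)C)Cc1ccc(O[Si](C)(C)C(C)(C)C)c(OC)c1
F5 | step 8 | (R)-2-(5-bromo-2-hydroxy-3-methoxyphenyl)-3-(4-hydroxy-3-methoxyphenyl)propyl acetate | CC(=O)OC[C@@H](c1cc(Br)cc(OC)c1O)Cc1ccc(O)c(OC)c1
F6 | step 11 | (1S,2R)-2-(5-bromo-2-hydroxy-3-methoxyphenyl)-1-(4-hydroxy-3-methoxyphenyl)propane-1,3-diol | OC[C@@H](c1cc(Br)cc(OC)c1O)[C@H](O)c1ccc(O)c(OC)c1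
F7 | step 11 | 4-[(R)-2-(5-bromo-2-hydroxy-3-methoxyphenyl)-3-hydroxypropylidene]-2-methoxycyclohexa-2,5-dien-1-one | COC1=CC(=C[C@@H](CO)c2cc(Br)cc(OC)c2O)C=CC1=O
F0 | step 22 | none | none
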